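## Retrosynthetic overview

1. Target ⇐ pentacyclic 2‑ketone (Luche reduction sets C2) ⇐ ring C closed at C1–C16 by enolate addition–elimination on a 2‑chloro‑3‑acylfuran.
2. C3=C4 by dehydrogenation of the ring A ketone; 10β‑H (trans‑decalin) by hydrogen‑atom‑transfer reduction of a 1(10)‑en‑2‑one.
3. Key disconnection C9–C11: the α‑carbon of a 3‑acetylfuran as an enolonium, joined to the γ‑carbon of the ring A dienol ether; this unites the two fragments and sets the C9 quaternary centre.
4. Ring A and the γ‑lactone together: intramolecular Michael addition/aldol condensation of an acetylacrylate ester onto the ring B ketone (sets C5).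
5. Ring B with C7/C8: all‑cis hydrogenation of 2,3‑dimethylhydroquinone, then lipase desymmetrisation. Ring order: B → lactone + A → C.

Numbering and faces: clerodane numbering for the polycycles (C1–C10 decalin, C11–C12 chain, C13–C16 furan, C17 = 8‑Me, C18 = lactone C=O on C4, C19 = lactone CH2 on C5, C20 = 9‑Me); α is the face of the 7‑acetoxy group.

Assumption: centres written without configuration in a SMILES (C5/C9 before ring A exists; C4 and C9 in 9; C4 in 10, 16, 17) are epimer mixtures that are later planarised or equilibrated.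

## Route

Step 1
Reactants: 1 2,3-dimethylbenzene-1,4-diol
Product: 2 (1R,2S,3R,4S)-2,3-dimethylcyclohexane-1,4-diol (all-cis meso diol)
Conditions: H2 (50 bar), 5% Rh/Al2O3, EtOH, 60 °C
Reagents that add atoms: none
Why: Heterogeneous arene hydrogenation delivers all hydrogens to one face of the adsorbed ring, so both hydroxyls and both methyls end up cis and the product is the meso diol.

Step 2
Reactants: 2 (1R,2S,3R,4S)-2,3-dimethylcyclohexane-1,4-diol
Product: 3 (1R,2S,3R,4S)-4-hydroxy-2,3-dimethylcyclohexyl acetate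
Conditions: Burkholderia cepacia lipase, vinyl acetate, t-BuOMe, 30 °C
Reagents that add atoms: vinyl acetate CC(=O)OC=C
Why: Enzymatic desymmetrisation of a meso diol by irreversible transesterification acylates the (R)-carbinol (large CHMe versus medium CH2 flank, Kazlauskas rule), which fixes the absolute configuration and installs the C7 acetate that is carried to the target.

Step 3
Reactants: 3 (1R,2S,3R,4S)-4-hydroxy-2,3-dimethylcyclohexyl acetate
Product: 4 (1R,2S,3R)-2,3-dimethyl-4-oxocyclohexyl acetate
Conditions: Dess–Martin periodinane, CH2Cl2, 0 °C → rt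
Reagents that add atoms: none
Why: Dess–Martin oxidation of the remaining secondary alcohol is neutral enough to leave the acetate and the C7/C8 centres untouched, and the labile α-methyl centre (future C9) is rebuilt later.

Step 4
Reactants: 4 (1R,2S,3R)-2,3-dimethyl-4-oxocyclohexyl acetate
Product: 5 (1R,2S)-5-(hydroxymethyl)-2,3-dimethyl-4-oxocyclohexyl acetate
Conditions: 37% aq. HCHO, L-proline (20 mol%), DMSO, rt
Reagents that add atoms: formaldehyde C=O
Why: Proline enamine catalysis (direct aldol with formaldehyde) engages only the less substituted α-CH2 and introduces the future C19 as CH2OH; no lasting stereocentre is set because this carbon is enolised again in step 6.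

Step 5
Reactants: 5 (1R,2S)-5-(hydroxymethyl)-2,3-dimethyl-4-oxocyclohexyl acetate; 6 (E)-4-oxopent-2-enoic acid
Product: 7 [(4S,5R)-5-acetoxy-3,4-dimethyl-2-oxocyclohexyl]methyl (E)-4-oxopent-2-enoate
Conditions: DIC, DMAP (5 mol%), CH2Cl2, 0 °C
Reagents that add atoms: none
Why: Steglich (carbodiimide) esterification of the primary alcohol attaches C18, C4, C3, C2 and C1 as a tether without touching the secondary acetate.

Step 6
Reactants: 7 [(4S,5R)-5-acetoxy-3,4-dimethyl-2-oxocyclohexyl]methyl (E)-4-oxopent-2-enoate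
Product: 9 7α-acetoxy-2-oxo-11,12,13,14,15,16-hexanor-neo-clerod-1(10)-en-18,19-olide, via spirolactone Michael adduct 8 (not isolated)
Conditions: TsOH·H2O (0.3 equiv), PhMe, 60 °C then reflux (Dean–Stark)
Reagents that add atoms: none
Why: Acid-catalysed Robinson-type annulation in which the ring-ketone enol adds 5-exo-trig to the tethered alkene carbon β to the methyl ketone (intramolecular Michael addition, closing the γ-lactone and creating quaternary C5 from the face opposite the axial 7-acetoxy group, so C19 ends α), after which the methyl ketone undergoes aldol condensation onto C10 to close ring A.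

Step 7
Reactants: 9 7α-acetoxy-2-oxo-11,12,13,14,15,16-hexanor-neo-clerod-1(10)-en-18,19-olide
Product: 10 7α-acetoxy-2-(tert-butyldimethylsilyloxy)-11,12,13,14,15,16-hexanor-neo-cleroda-1,9-dien-18,19-olide
Conditions: TBSOTf, Et3N, CH2Cl2, 0 °C → rt
Reagents that add atoms: tert-butyldimethylsilyl triflate CC(C)(C)[Si](C)(C)OS(=O)(=O)C(F)(F)F
Why: O-Silylation under equilibrating conditions removes the γ-hydrogen at C9 to give the extended (heteroannular) dienol ether, the same regiochemistry as the 3,5-dienol ethers of steroidal 4-en-3-ones, which makes C9 a soft γ-nucleophile.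

Step 8
Reactants: 11 furan-3-carboxylic acid
Product: 12 2-chlorofuran-3-carboxylic acid
Conditions: LiN(iPr)2 (2.2 equiv), THF, −78 °C; C2Cl6; then aq. HCl
Reagents that add atoms: hexachloroethane ClC(Cl)(Cl)C(Cl)(Cl)Cl
Why: Directed ortho-metalation places the second lithium at C2 next to the carboxylate, and the dianion is chlorinated by hexachloroethane.

Step 9
Reactants: 12 2-chlorofuran-3-carboxylic acid
Product: 13 1-(2-chlorofuran-3-yl)ethan-1-one
Conditions: MeLi (2.2 equiv), Et2O, 0 °C → rt; then H2O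
Reagents that add atoms: methyllithium [Li]C
Why: Addition of methyllithium to the lithium carboxylate gives a stable gem-diolate that collapses to the methyl ketone on work-up, the new methyl carbon being the future C11.

Step 10
Reactants: 13 1-(2-chlorofuran-3-yl)ethan-1-one
Product: 14 [1-(2-chlorofuran-3-yl)ethenyl]oxy(trimethyl)silane
Conditions: TMSOTf, Et3N, CH2Cl2, 0 °C
Reagents that add atoms: trimethylsilyl triflate C[Si](C)(C)OS(=O)(=O)C(F)(F)F
Why: Soft enolisation and O-silylation give the silyl enol ether from which the enolonium is generated.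

Step 11
Reactants: 14 [1-(2-chlorofuran-3-yl)ethenyl]oxy(trimethyl)silane; 10 7α-acetoxy-2-(tert-butyldimethylsilyloxy)-11,12,13,14,15,16-hexanor-neo-cleroda-1,9-dien-18,19-olide
Product: 16 7α-acetoxy-16-chloro-15,16-epoxy-2,12-dioxo-neo-cleroda-1(10),13(16),14-trien-18,19-olide, via enolonium iodane 15 (not isolated)
Conditions: PhI(OAc)2, BF3·OEt2, CH2Cl2, −78 °C (5 min with 14); then 10, −78 → −40 °C
Reagents that add atoms: none
Why: Proposed new method: PhI(OAc)2/BF3 converts 14 into a C-bound α-keto λ3-iodane (enolonium) whose α-carbon C11, normally nucleophilic, is attacked by the γ-carbon C9 of dienol ether 10, also normally nucleophilic, with loss of iodobenzene to give the 1,6-diketone and restore the enone; attack is expected at γ because it returns the conjugated enone (as in 6-substitution of steroidal 3,5-dienol ethers and vinylogous Mukaiyama reactions) and from the β-face because the α-face of C9 is shielded by the pseudo-axial C8 methyl and the axial C19 methylene, which sets the C9 quaternary centre (C11 β, C20 α); the closest known reactions are the cross-coupling of two silyl enol ethers through enolonium species to unsymmetrical 1,4-diketones and the γ-alkylation of silyl dienol ethers.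

Step 12
Reactants: 16 7α-acetoxy-16-chloro-15,16-epoxy-2,12-dioxo-neo-cleroda-1(10),13(16),14-trien-18,19-olide
Product: 17 7α-acetoxy-16-chloro-15,16-epoxy-2,12-dioxo-neo-cleroda-13(16),14-dien-18,19-olide
Conditions: Mn(dpm)3 (10 mol%, dpm = dipivaloylmethanate), PhSiH3, i-PrOH, CH2Cl2, rt, argon
Reagents that add atoms: none
Why: Manganese hydride hydrogen-atom-transfer conjugate reduction (Magnus type) delivers H to the hindered β-carbon C10 from the β-face, opposite the axial α-groups C19 and C20 that flank it, which gives the trans-decalin while sparing the chlorofuran and both ketones.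

Step 13
Reactants: 17 7α-acetoxy-16-chloro-15,16-epoxy-2,12-dioxo-neo-cleroda-13(16),14-dien-18,19-olide
Product: 18 7α-acetoxy-16-chloro-15,16-epoxy-2,12-dioxo-neo-cleroda-3,13(16),14-trien-18,19-olide
Conditions: IBX (1.5 equiv), DMSO, 70 °C
Reagents that add atoms: none
Why: IBX dehydrogenation of the ring A ketone (Nicolaou) should remove the C3 and C4 hydrogens, because C4–H is also α to the lactone carbonyl and the product is a doubly conjugated ene-dione, while the furyl ketone has no β-hydrogen.

Step 14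
Reactants: 18 7α-acetoxy-16-chloro-15,16-epoxy-2,12-dioxo-neo-cleroda-3,13(16),14-trien-18,19-olide
Product: 19 7α-acetoxy-15,16-epoxy-2,12-dioxo-1,16-cyclo-neo-cleroda-3,13(16),14-trien-18,19-olide
Conditions: Cs2CO3, DMF, rt
Reagents that add atoms: none
Why: Proposed new method: base generates the only ring A enolate that can cyclise (C1, the α'-position of the ene-dione), which adds to C16, the β-carbon of the 3-acyl-2-chlorofuran (a vinylogous acid chloride), and expels chloride (intramolecular addition–elimination, SNAr-type C-arylation) to close the seven-membered ring C, after which the acidic C1–H equilibrates to the 1β-furyl, 1α-H isomer required by the trans ring fusion; the closest known reactions are SNAr displacements on 2-halo-3-acyl or nitro furans and thiophenes and intramolecular enolate arylations.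

Step 15
Reactants: 19 7α-acetoxy-15,16-epoxy-2,12-dioxo-1,16-cyclo-neo-cleroda-3,13(16),14-trien-18,19-olide
Product: 20 7α-acetoxy-15,16-epoxy-2α-hydroxy-12-oxo-1,16-cyclo-neo-cleroda-3,13(16),14-trien-18,19-olide (CNP0182929.1)
Conditions: NaBH4, CeCl3·7H2O, MeOH, −78 °C
Reagents that add atoms: none
Why: Luche reduction takes the more electrophilic ene-dione ketone 1,2 in preference to the furyl ketone (a vinylogous ester), and axial hydride attack from the β-face gives the equatorial 2α-alcohol.

## Compound list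

1 | 2,3-dimethylbenzene-1,4-diol | Cc1c(O)ccc(O)c1C | starting material
2 | (1R,2S,3R,4S)-2,3-dimethylcyclohexane-1,4-diol (all-cis, meso) | O[C@@H]1CC[C@H](O)[C@H](C)[C@@H]1C | intermediate
3 | (1R,2S,3R,4S)-4-hydroxy-2,3-dimethylcyclohexyl acetate | CC(=O)O[C@@H]1CC[C@H](O)[C@H](C)[C@@H]1C | intermediate
4 | (1R,2S,3R)-2,3-dimethyl-4-oxocyclohexyl acetate | CC(=O)O[C@@H]1CCC(=O)[C@H](C)[C@@H]1C | intermediate
5 | (1R,2S)-5-(hydroxymethyl)-2,3-dimethyl-4-oxocyclohexyl acetate (epimers at C3 and C5) | CC(=O)O[C@@H]1CC(CO)C(=O)C(C)[C@@H]1C | intermediate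
6 | (E)-4-oxopent-2-enoic acid | CC(=O)/C=C/C(=O)O | starting material
7 | [(4S,5R)-5-acetoxy-3,4-dimethyl-2-oxocyclohexyl]methyl (E)-4-oxopent-2-enoate (epimers at C1 and C3 of the ring) | CC(=O)O[C@@H]1CC(COC(=O)/C=C/C(C)=O)C(=O)C(C)[C@@H]1C | intermediate
8 | (5S,8S,9R)-7,8-dimethyl-3,6-dioxo-4-(2-oxopropyl)-2-oxaspiro[4.5]decan-9-yl acetate (epimers at C4 and C7) | CC(=O)O[C@@H]1C[C@]2(COC(=O)C2CC(C)=O)C(=O)C(C)[C@@H]1C | intermediate
9 | 7α-acetoxy-2-oxo-11,12,13,14,15,16-hexanor-neo-clerod-1(10)-en-18,19-olide (C19 α; epimers at C4 and C9) | CC(=O)O[C@@H]1C[C@@]23COC(=O)C2CC(=O)C=C3C(C)[C@@H]1C | intermediate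
10 | 7α-acetoxy-2-(tert-butyldimethylsilyloxy)-11,12,13,14,15,16-hexanor-neo-cleroda-1,9-dien-18,19-olide (epimers at C4) | CC(=O)O[C@@H]1C[C@@]23COC(=O)C2CC(O[Si](C)(C)C(C)(C)C)=CC3=C(C)[C@@H]1C | intermediate
11 | furan-3-carboxylic acid | OC(=O)c1ccoc1 | starting material
12 | 2-chlorofuran-3-carboxylic acid | OC(=O)c1ccoc1Cl | intermediate
13 | 1-(2-chlorofuran-3-yl)ethan-1-one | CC(=O)c1ccoc1Cl | intermediate
14 | [1-(2-chlorofuran-3-yl)ethenyl]oxy(trimethyl)silane | C=C(O[Si](C)(C)C)c1ccoc1Cl | intermediate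
15 | 2-[acetoxy(phenyl)-λ3-iodanyl]-1-(2-chlorofuran-3-yl)ethan-1-one (BF3-activated enolonium) | CC(=O)OI(c1ccccc1)CC(=O)c1ccoc1Cl | intermediate
16 | 7α-acetoxy-16-chloro-15,16-epoxy-2,12-dioxo-neo-cleroda-1(10),13(16),14-trien-18,19-olide (epimers at C4) | CC(=O)O[C@@H]1C[C@@]23COC(=O)C2CC(=O)C=C3[C@@](C)(CC(=O)c2ccoc2Cl)[C@@H]1C | intermediate
17 | 7α-acetoxy-16-chloro-15,16-epoxy-2,12-dioxo-neo-cleroda-13(16),14-dien-18,19-olide (10β-H; epimers at C4) | CC(=O)O[C@@H]1C[C@@]23COC(=O)C2CC(=O)C[C@@H]3[C@@](C)(CC(=O)c2ccoc2Cl)[C@@H]1C | intermediate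
18 | 7α-acetoxy-16-chloro-15,16-epoxy-2,12-dioxo-neo-cleroda-3,13(16),14-trien-18,19-olide | CC(=O)O[C@@H]1C[C@@]23COC(=O)C2=CC(=O)C[C@@H]3[C@@](C)(CC(=O)c2ccoc2Cl)[C@@H]1C | intermediate
19 | 7α-acetoxy-15,16-epoxy-2,12-dioxo-1,16-cyclo-neo-cleroda-3,13(16),14-trien-18,19-olide (1α-H) | CC(=O)O[C@@H]1C[C@@]23COC(=O)C2=CC(=O)[C@H]2c4occc4C(=O)C[C@@](C)([C@@H]1C)[C@@H]23 | intermediate
20 | 7α-acetoxy-15,16-epoxy-2α-hydroxy-12-oxo-1,16-cyclo-neo-cleroda-3,13(16),14-trien-18,19-olide (CNP0182929.1) | CC(=O)O[C@@H]1C[C@@]23COC(=O)C2=C[C@H](O)[C@H]2c4occc4C(=O)C[C@@](C)([C@@H]1C)[C@@H]23 | target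

## Step count and risks

Total steps: 15. Longest linear sequence: 12 (steps 1–7 and 11–15); the furan branch is steps 8–10.

Three steps most likely to fail:

Step 11 (enolonium γ-coupling). The dienol ether may react at C1 instead of C9, may form as the cross-conjugated isomer in step 7, or may not react at the fully substituted γ-carbon. The fallback builds the quaternary centre first on the monocyclic ketone, whose enol ether has only one nucleophilic carbon. Setting out from 4, TMSCl/NaI/Et3N in MeCN gives the thermodynamic enol ether (1R,2S)-2,3-dimethyl-4-(trimethylsilyloxy)cyclohex-3-en-1-yl acetate F1. Reaction of this with enolonium 15 (generated from 14 as in step 11) gives, anti to the neighbouring C8 methyl, the 1,4-diketone (1R,2S,3S)-3-[2-(2-chlorofuran-3-yl)-2-oxoethyl]-2,3-dimethyl-4-oxocyclohexyl acetate F2. Proline/formaldehyde hydroxymethylation at the only ring α-CH2 gives the hydroxymethyl diketone F3, DIC esterification with 6 gives the acetylacrylate ester F4, and TsOH in refluxing toluene takes this through the spirolactone Michael adduct F5 and aldol condensation back to the route at 16.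

Step 6 (tethered Michael/aldol). The β-acyloxy ketone may lose acetylacrylic acid faster than it cyclises. The fallback makes the C5–C4 bond intermolecularly with a 1,3-dicarbonyl donor and closes the lactone afterwards by C–O bond formation. Setting out from 4, tert-butoxybis(dimethylamino)methane gives the enaminone F6, and mild aqueous acid gives the hydroxymethylene ketone F7. Et3N-catalysed Michael addition to methyl (E)-4-oxopent-2-enoate gives the α-formyl quaternary keto ester F8. NaBH4 at −78 °C reduces only the aldehyde, and the alcohol lactonises onto the methyl ester to return to the route at 8, which is cyclised with TsOH to 9 as in step 6.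

Step 13 (IBX regiochemistry). IBX may dehydrogenate 17 towards C1/C10 or over-oxidise. The fallback introduces the C3=C4 bond one stage earlier, where only one direction is possible, and carries it through masked. Setting out from 16, IBX gives the cross-conjugated dienone F9, and thiophenol/Et3N adds at C3 to give the 3-phenylthio enone F10. The manganese hydride reduction of step 12 then reduces the only remaining alkene to give the 3-phenylthio ketone F11. Cs2CO3 in DMF both expels thiophenolate through the lactone enolate (re-forming C3=C4) and closes ring C, returning to the route at 19.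

## Further compounds

F1 | step 11 | (1R,2S)-2,3-dimethyl-4-(trimethylsilyloxy)cyclohex-3-en-1-yl acetate | CC(=O)O[C@@H]1CCC(O[Si](C)(C)C)=C(C)[C@@H]1C
F2 | step 11 | (1R,2S,3S)-3-[2-(2-chlorofuran-3-yl)-2-oxoethyl]-2,3-dimethyl-4-oxocyclohexyl acetate | CC(=O)O[C@@H]1CCC(=O)[C@@](C)(CC(=O)c2ccoc2Cl)[C@@H]1C
F3 | step 11 | (1R,2S,3S)-3-[2-(2-chlorofuran-3-yl)-2-oxoethyl]-5-(hydroxymethyl)-2,3-dimethyl-4-oxocyclohexyl acetate (epimers at C5) | CC(=O)O[C@@H]1CC(CO)C(=O)[C@@](C)(CC(=O)c2ccoc2Cl)[C@@H]1C
F4 | step 11 | [(3S,4S,5R)-5-acetoxy-3-[2-(2-chlorofuran-3-yl)-2-oxoethyl]-3,4-dimethyl-2-oxocyclohexyl]methyl (E)-4-oxopent-2-enoate | CC(=O)O[C@@H]1CC(COC(=O)/C=C/C(C)=O)C(=O)[C@@](C)(CC(=O)c2ccoc2Cl)[C@@H]1C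
F5 | step 11 | (5S,7S,8S,9R)-7-[2-(2-chlorofuran-3-yl)-2-oxoethyl]-7,8-dimethyl-3,6-dioxo-4-(2-oxopropyl)-2-oxaspiro[4.5]decan-9-yl acetate (epimers at C4) | CC(=O)O[C@@H]1C[C@]2(COC(=O)C2CC(C)=O)C(=O)[C@@](C)(CC(=O)c2ccoc2Cl)[C@@H]1C
F6 | step 6 | (1R,2S)-5-[(dimethylamino)methylidene]-2,3-dimethyl-4-oxocyclohexyl acetate | CC(=O)O[C@@H]1CC(=CN(C)C)C(=O)C(C)[C@@H]1C
F7 | step 6 | (1R,2S)-5-(hydroxymethylidene)-2,3-dimethyl-4-oxocyclohexyl acetate | CC(=O)O[C@@H]1CC(=CO)C(=O)C(C)[C@@H]1C
F8 | step 6 | methyl 2-[(1S,4S,5R)-5-acetoxy-1-formyl-3,4-dimethyl-2-oxocyclohexyl]-4-oxopentanoate (epimers at C2 of the chain and C3 of the ring) | CC(=O)O[C@@H]1C[C@@](C=O)(C(CC(C)=O)C(=O)OC)C(=O)C(C)[C@@H]1C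
F9 | step 13 | 7α-acetoxy-16-chloro-15,16-epoxy-2,12-dioxo-neo-cleroda-1(10),3,13(16),14-tetraen-18,19-olide | CC(=O)O[C@@H]1C[C@@]23COC(=O)C2=CC(=O)C=C3[C@@](C)(CC(=O)c2ccoc2Cl)[C@@H]1C
F10 | step 13 | 7α-acetoxy-16-chloro-15,16-epoxy-2,12-dioxo-3-(phenylthio)-neo-cleroda-1(10),13(16),14-trien-18,19-olide (epimers at C3 and C4) | CC(=O)O[C@@H]1C[C@@]23COC(=O)C2C(Sc4ccccc4)C(=O)C=C3[C@@](C)(CC(=O)c2ccoc2Cl)[C@@H]1C
F11 | step 13 | 7α-acetoxy-16-chloro-15,16-epoxy-2,12-dioxo-3-(phenylthio)-neo-cleroda-13(16),14-dien-18,19-olide (10β-H; epimers at C3 and C4) | CC(=O)O[C@@H]1C[C@@]23COC(=O)C2C(Sc4ccccc4)C(=O)C[C@@H]3[C@@](C)(CC(=O)c2ccoc2Cl)[C@@H]1C
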